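**Plan**

- Retrosynthesis: the CH2–C6 bond of the dienone ring is cut first, then ring bonds C5–C6 and C2–C3 together (ring numbering: C1 ring ketone, C2 butanoyl-bearing, C3 and C5 enol carbons, C4 quaternary, C6 bridge-bearing).
- Enabling feature: C3 and C5 are both carboxyl-level carbons on the one quaternary C4, and C2 and C6 are the central and terminal carbons of a 1,3-diketone (C1 plus the butanoyl C=O). The ring is therefore a methyl(prenyl)malonyl 1,3-dielectrophile laid across heptane-2,4-dione.
- C4 is stereogenic only because C2 and C6 differ, so a malonyl unit with unequal carbonyls (acid chloride, ester) turns the site order of a [3+3] double C-acylation into absolute configuration.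
- Forward: mixed methylmalonate, asymmetric prenylation, acid chloride/ester, [3+3] annulation to the only carbocycle that is built (the arene is bought as methylphloroglucinol), then bridge formation with aminomethylated aspidinol.
- Stereochemistry: the single stereocentre is set by catalyst-controlled phase-transfer prenylation (step 3) and is carried, not created, through the key step.

Key step: step 6

Remark: descriptors of the dienone ring refer to the tautomer of the target formula. The (S,S) catalyst of step 3 is assumed to give (S)-4, as expected for simple allylic bromides; should the sense prove opposite, the (R,R) catalyst is used and nothing else changes.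

**Route**

Step 1
Reactants: 1 2,2,5-trimethyl-1,3-dioxane-4,6-dione (methyl Meldrum's acid)
Product: 2 3-(tert-butoxy)-2-methyl-3-oxopropanoic acid (racemic)
Conditions: t-BuOH, reflux
Reagents that add atoms: tert-butanol, CC(C)(C)O
Why: Alcoholysis of the cyclic acylal (Meldrum's acid ring opening) by tert-butanol should give the malonic half-ester with loss of acetone, the standard entry to mono-tert-butyl malonates.

Step 2
Reactants: 2 3-(tert-butoxy)-2-methyl-3-oxopropanoic acid
Product: 3 1-tert-butyl 3-(2,2-diphenylethyl) 2-methylpropanedioate (racemic)
Conditions: Ph2CHCH2OH, N-(3-dimethylaminopropyl)-N'-ethylcarbodiimide hydrochloride (EDC·HCl), 4-(dimethylamino)pyridine (cat.), CH2Cl2, 0 °C to rt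
Reagents that add atoms: 2,2-diphenylethanol, OCC(c1ccccc1)c1ccccc1
Why: Steglich esterification of the free acid with a primary alcohol should install a second ester that is cleavable independently of the tert-butyl ester and, being primary, can later serve as the Claisen electrophile.

Step 3
Reactants: 3 1-tert-butyl 3-(2,2-diphenylethyl) 2-methylpropanedioate
Product: 4 1-tert-butyl 3-(2,2-diphenylethyl) (2S)-2-methyl-2-(3-methylbut-2-en-1-yl)propanedioate
Conditions: prenyl bromide, (S,S)-3,4,5-trifluorophenyl-NAS bromide (N-spiro bis(binaphthyl)ammonium bromide, C56H34BrF6N; cat.), 50% aq. KOH, toluene, −40 °C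
Reagents that add atoms: 1-bromo-3-methylbut-2-ene (prenyl bromide), CC(C)=CCBr
Why: Asymmetric phase-transfer alkylation of an α-methylmalonate with one tert-butyl and one 2,2-diphenylethyl ester, in which the chiral ammonium cation pairs with the enolate and shields one face so that SN2 attack on prenyl bromide sets the quaternary stereocentre as (S); the method is precedented for allylic and benzylic bromides on this malonate class and the esters should survive the cold biphasic base.

Step 4
Reactants: 4 1-tert-butyl 3-(2,2-diphenylethyl) (2S)-2-methyl-2-(3-methylbut-2-en-1-yl)propanedioate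
Product: 6 (2R)-2-[(2,2-diphenylethoxy)carbonyl]-2,5-dimethylhex-4-enoic acid, via trimethylsilyl ester 5 (not isolated)
Conditions: Me3SiOSO2CF3, 2,6-lutidine, CH2Cl2, 0 °C to rt; aq. citric acid work-up
Reagents that add atoms: none
Why: Silyl triflate-mediated tert-butyl ester cleavage (carbonyl O-silylation, loss of the tert-butyl cation as isobutene, hydrolysis of silyl ester 5 on work-up) is chosen over protic acid because the buffered medium should not protonate the prenyl alkene and so avoids lactonization onto it, while the primary ester and the quaternary centre are untouched (the descriptor changes only through the priority rules).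

Step 5
Reactants: 6 (2R)-2-[(2,2-diphenylethoxy)carbonyl]-2,5-dimethylhex-4-enoic acid
Product: 7 2,2-diphenylethyl (2S)-2-(carbonochloridoyl)-2,5-dimethylhex-4-enoate
Conditions: 1-chloro-N,N,2-trimethylprop-1-en-1-amine, CH2Cl2, 0 °C to rt; used without purification
Reagents that add atoms: 1-chloro-N,N,2-trimethylprop-1-en-1-amine (Ghosez reagent), CC(C)=C(Cl)N(C)C
Why: Acid chloride formation with an α-chloroenamine under neutral conditions (no HCl, so the prenyl alkene is safe) should give a non-enolizable, configurationally secure acyl chloride beside a far less reactive hindered ester, which is the reactivity gap the key step needs.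

Step 6
Reactants: 7 2,2-diphenylethyl (2S)-2-(carbonochloridoyl)-2,5-dimethylhex-4-enoate; 8 heptane-2,4-dione
Product: 11 (4R)-2-butanoyl-3,5-dihydroxy-4-methyl-4-(3-methylbut-2-en-1-yl)cyclohexa-2,5-dien-1-one, via dilithium dienolate 9 (not isolated), via open-chain triketo ester 10 (not isolated)
Conditions: 8 (2.2 equiv), LiN(iPr)2 (4.4 equiv), THF, −78 to 0 °C; then 7, −78 °C, slow addition; then rt to 50 °C; aq. HCl
Reagents that add atoms: none
Why: Two equivalents of LiN(iPr)2 convert 8 into dienolate 9, whose terminal carbon (the most basic and most nucleophilic site) should be acylated at −78 °C by the acid chloride of 7 far faster than by its hindered ester, giving the lithium enolate of triketo ester 10 (ring bond C5–C6); excess 9 then deprotonates 10 to its dianion and, on warming, the carbon between the C5 and C7 carbonyls of the decanoate chain attacks the ester carbonyl and expels 2,2-diphenylethoxide (ring bond C2–C3). The closest known reaction types are the terminal C-acylation of 1,3-diketone dianions by acid chlorides and the Claisen (Dieckmann-type) cyclization of 3,5,7-triketo esters to acylphloroglucinols, run here in one pot as a [3+3] double acylation. The ring closes in a 6-(enolexo)-exo-trig mode, helped by the gem-disubstituted C4 and driven by formation of the doubly stabilized anion of the cyclic β-triketone. No stereocentre is created, since C4 comes from 7, but which enantiomer of the ring results depends only on which carbonyl meets which carbon, so the acid chloride/ester gap of 7 and the terminal/central gap of 9 together translate (S)-7 into (4R)-11. The selectivities needed are terminal-before-central acylation (central acylation followed by closure through the methyl group would give the enantiomer), methyl-over-methylene deprotonation of 8 (the other regioisomer would give a separable constitutional isomer, not the enantiomer) and C- over O-acylation in the closure; these should be secured by slow addition of 7 to an excess of preformed 9 at low temperature, by kinetic deprotonation at the less substituted carbon, and by the reversibility of O-acylation against the irreversible deprotonation of the C-acylated product.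

Step 7
Reactants: 12 2-methylbenzene-1,3,5-triol (2-methylphloroglucinol)
Product: 13 1-(2,4,6-trihydroxy-3-methylphenyl)butan-1-one
Conditions: n-PrCOCl, AlCl3, PhNO2, 0 to 50 °C; aq. HCl
Reagents that add atoms: butanoyl chloride, CCCC(=O)Cl
Why: Friedel–Crafts acylation of the strongly activated phloroglucinol ring, in which the two free positions are equivalent by symmetry and the first ketone deactivates the ring towards a second acylation, should give a single mono-ketone.

Step 8
Reactants: 13 1-(2,4,6-trihydroxy-3-methylphenyl)butan-1-one
Product: 14 1-(2,6-dihydroxy-4-methoxy-3-methylphenyl)butan-1-one (aspidinol)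
Conditions: Me2SO4 (1 equiv), K2CO3 (1 equiv), acetone, rt
Reagents that add atoms: dimethyl sulfate, COS(=O)(=O)OC
Why: Williamson-type O-methylation with one equivalent of base should take place at the 4-hydroxyl, which is the most acidic (para to the ketone) and the only one not held in the hydrogen-bond chelate with the carbonyl.

Step 9
Reactants: 14 1-(2,6-dihydroxy-4-methoxy-3-methylphenyl)butan-1-one
Product: 15 1-{3-[(dimethylamino)methyl]-2,6-dihydroxy-4-methoxy-5-methylphenyl}butan-1-one
Conditions: Me2NCH2NMe2, EtOH, rt
Reagents that add atoms: N,N,N',N'-tetramethylmethanediamine, CN(C)CN(C)C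
Why: Mannich aminomethylation with the aminal as iminium source should occur at the only free, strongly activated ring position (between hydroxyl and methoxyl) at a temperature too low for quinone methide formation, so no diarylmethane should arise.

Step 10
Reactants: 11 (4R)-2-butanoyl-3,5-dihydroxy-4-methyl-4-(3-methylbut-2-en-1-yl)cyclohexa-2,5-dien-1-one; 15 1-{3-[(dimethylamino)methyl]-2,6-dihydroxy-4-methoxy-5-methylphenyl}butan-1-one
Product: 17 (4R)-2-butanoyl-6-[(3-butanoyl-2,4-dihydroxy-6-methoxy-5-methylphenyl)methyl]-3,5-dihydroxy-4-methyl-4-(3-methylbut-2-en-1-yl)cyclohexa-2,5-dien-1-one, via ortho-quinone methide 16 (not isolated)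
Conditions: toluene, 90 °C, N2 stream
Reagents that add atoms: none
Why: Proton transfer from the vinylogous acid 11 to the benzylic amine gives an ammonium enolate pair, thermal loss of dimethylamine gives ortho-quinone methide 16, and Michael addition of C6 of 11 (its only unsubstituted nucleophilic carbon) followed by rearomatization should form the methylene bridge; this is the Mannich-base alkylation of 1,3-dicarbonyl compounds, cross-selective because neither partner has a second free position, and the quaternary stereocentre cannot epimerize.

**Compound list**

1 | 2,2,5-trimethyl-1,3-dioxane-4,6-dione | CC1C(=O)OC(C)(C)OC1=O | starting material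
2 | 3-(tert-butoxy)-2-methyl-3-oxopropanoic acid (racemic) | CC(C(=O)O)C(=O)OC(C)(C)C | intermediate
3 | 1-tert-butyl 3-(2,2-diphenylethyl) 2-methylpropanedioate (racemic) | CC(C(=O)OCC(c1ccccc1)c1ccccc1)C(=O)OC(C)(C)C | intermediate
4 | 1-tert-butyl 3-(2,2-diphenylethyl) (2S)-2-methyl-2-(3-methylbut-2-en-1-yl)propanedioate | O=C(OCC(c1ccccc1)c1ccccc1)[C@](C)(CC=C(C)C)C(=O)OC(C)(C)C | intermediate
5 | 1-(2,2-diphenylethyl) 3-(trimethylsilyl) (2S)-2-methyl-2-(3-methylbut-2-en-1-yl)propanedioate (not isolated) | O=C(OCC(c1ccccc1)c1ccccc1)[C@](C)(CC=C(C)C)C(=O)O[Si](C)(C)C | intermediate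
6 | (2R)-2-[(2,2-diphenylethoxy)carbonyl]-2,5-dimethylhex-4-enoic acid | O=C(OCC(c1ccccc1)c1ccccc1)[C@](C)(CC=C(C)C)C(=O)O | intermediate
7 | 2,2-diphenylethyl (2S)-2-(carbonochloridoyl)-2,5-dimethylhex-4-enoate | O=C(OCC(c1ccccc1)c1ccccc1)[C@](C)(CC=C(C)C)C(=O)Cl | intermediate
8 | heptane-2,4-dione | CCCC(=O)CC(C)=O | starting material
9 | dilithium hepta-1,3-diene-2,4-diolate (not isolated) | [Li+].[Li+].C=C([O-])C=C([O-])CCC | intermediate
10 | 2,2-diphenylethyl (2R)-2-methyl-2-(3-methylbut-2-en-1-yl)-3,5,7-trioxodecanoate (formed as its lithium enolate, not isolated) | O=C(OCC(c1ccccc1)c1ccccc1)[C@](C)(CC=C(C)C)C(=O)CC(=O)CC(=O)CCC | intermediate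
11 | (4R)-2-butanoyl-3,5-dihydroxy-4-methyl-4-(3-methylbut-2-en-1-yl)cyclohexa-2,5-dien-1-one | CCCC(=O)C1=C(O)[C@](C)(CC=C(C)C)C(O)=CC1=O | intermediate
12 | 2-methylbenzene-1,3,5-triol | Cc1c(O)cc(O)cc1O | starting material
13 | 1-(2,4,6-trihydroxy-3-methylphenyl)butan-1-one | CCCC(=O)c1c(O)cc(O)c(C)c1O | intermediate
14 | 1-(2,6-dihydroxy-4-methoxy-3-methylphenyl)butan-1-one (aspidinol) | CCCC(=O)c1c(O)cc(OC)c(C)c1O | intermediate
15 | 1-{3-[(dimethylamino)methyl]-2,6-dihydroxy-4-methoxy-5-methylphenyl}butan-1-one | CCCC(=O)c1c(O)c(CN(C)C)c(OC)c(C)c1O | intermediate
16 | 2-butanoyl-3-hydroxy-5-methoxy-4-methyl-6-methylidenecyclohexa-2,4-dien-1-one (not isolated) | C=C1C(=O)C(C(=O)CCC)=C(O)C(C)=C1OC | intermediate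
17 | (4R)-2-butanoyl-6-[(3-butanoyl-2,4-dihydroxy-6-methoxy-5-methylphenyl)methyl]-3,5-dihydroxy-4-methyl-4-(3-methylbut-2-en-1-yl)cyclohexa-2,5-dien-1-one | CCCC(=O)C1=C(O)[C@](C)(CC=C(C)C)C(O)=C(Cc2c(O)c(C(=O)CCC)c(O)c(C)c2OC)C1=O | target

**Count and risks**

Total step count: 10. Longest linear sequence: 7 (steps 1 to 6, then step 10).

Steps most likely to fail:

1. Step 6. Acylation of the mono-enolate of 8 at its central carbon or on oxygen may compete with terminal acylation of the dienolate, which would erode enantiomeric purity, and the closure may stall at the open chain or divert to O-cyclization. The fallback reverses the order of bond formation and sets out from 4. Selective saponification of the primary 2,2-diphenylethyl ester (KOH, MeOH, rt) should give the tert-butyl half-ester acid F1, which the α-chloroenamine of step 5 converts into acid chloride F2. Soft-enolization C-acylation of 8 at its central carbon (MgCl2, pyridine, CH2Cl2) should give the triacylmethane ester F3. LiN(iPr)2 (3 equiv, THF, −78 °C to rt) then deprotonates the acetyl methyl group kinetically and Claisen closure onto the tert-butyl ester returns to the route at 11 with the same (4R) configuration.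

2. Step 10. Retro-Michael cleavage and re-addition may scramble the methylene bridge towards symmetrical dimers, or quinone methide formation may be sluggish. The fallback moves the aminomethyl handle to the other partner and sets out from 11. Treatment with Me2NCH2NMe2 (EtOH, rt) should give the trione Mannich base F4. Heating F4 with 14 and K2CO3 in 1,4-dioxane releases dimethylamine through the 2-methylidene trione, which the free ring position of 14 should trap, returning to the route at 17.

3. Step 4. The Lewis acid or adventitious protic acid may induce attack of the carboxyl group on the prenyl alkene, or cleavage of the hindered tert-butyl ester may be incomplete. The fallback installs the trisubstituted alkene only after the ester cleavage and sets out from 3. Allylation with allyl bromide under the conditions of step 3 should give the allyl diester F5. CF3CO2H in CH2Cl2 at 0 °C, harmless to a monosubstituted alkene, should give the allyl acid F6. Cross-metathesis with 2-methylbut-2-ene (second-generation Grubbs catalyst, CH2Cl2, 40 °C) returns to the route at 6.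

**Further compounds**

F1 | step 6 | (2S)-2-(tert-butoxycarbonyl)-2,5-dimethylhex-4-enoic acid | OC(=O)[C@](C)(CC=C(C)C)C(=O)OC(C)(C)C
F2 | step 6 | tert-butyl (2R)-2-(carbonochloridoyl)-2,5-dimethylhex-4-enoate | ClC(=O)[C@](C)(CC=C(C)C)C(=O)OC(C)(C)C
F3 | step 6 | tert-butyl (2S)-4-acetyl-2-methyl-2-(3-methylbut-2-en-1-yl)-3,5-dioxooctanoate | CCCC(=O)C(C(C)=O)C(=O)[C@](C)(CC=C(C)C)C(=O)OC(C)(C)C
F4 | step 10 | (4R)-2-butanoyl-6-[(dimethylamino)methyl]-3,5-dihydroxy-4-methyl-4-(3-methylbut-2-en-1-yl)cyclohexa-2,5-dien-1-one | CCCC(=O)C1=C(O)[C@](C)(CC=C(C)C)C(O)=C(CN(C)C)C1=O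
F5 | step 4 | 1-tert-butyl 3-(2,2-diphenylethyl) (2S)-2-methyl-2-(prop-2-en-1-yl)propanedioate | O=C(OCC(c1ccccc1)c1ccccc1)[C@](C)(CC=C)C(=O)OC(C)(C)C
F6 | step 4 | (2R)-2-[(2,2-diphenylethoxy)carbonyl]-2-methylpent-4-enoic acid | O=C(OCC(c1ccccc1)c1ccccc1)[C@](C)(CC=C)C(=O)O
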